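The data are calculated from invented constants; noise was put on by code.

At 2.0 h the flask beta is to be read, and one of the options for the next 2.0 h chosen.

the same everywhere: substrate 0.10 M

|  | partner | capture agent | temperature | remark | time |
|---|---|---|---|---|---|
| beta | 0.13 M | 0.10 M | 35 °C | the very flask that is asked about, followed so far |  |
| delta | 0.13 M | 0.067 M | 41 °C | run made earlier |  |
| flask | 0.130 M | 0.100 M | 35 °C |  | 2.0 h |

| run | time / min | target / % | substrate / % |
|---|---|---|---|
| beta | 6.00 | 3.8 | 25.9 |
| beta | 20.0 | 13.6 | 1.9 |
| beta | 30.0 | 17.0 | 0.2 |
| beta | 50.0 | 20.6 | 0 |
| beta | 80.0 | 21.7 | 0.4 |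
| delta | 5.00 | 5.9 | 13.2 |
| delta | 10.0 | 12.2 | 1.5 |
| delta | 15.0 | 15.7 | 0 |
| delta | 20.0 | 17.6 | 0.5 |
| delta | 25.0 | 20.4 | 0.4 |

(each reading ± 0.5 percentage points)

- Saturday's: at 2.0 h add partner, 50.0% of the amount charged, then wait 2.0 h
- Friday's: at 2.0 h raise the temperature by 15 K, then wait 2.0 h
- Sunday's: at 2.0 h take out 90% of the target then present, then wait 2.0 h
- Monday's: change nothing and wait 2.0 h more

- target that was removed still counts
- the analysis behind the earlier runs scatters by 0.5 percentage points, standard deviation
- additions bring no volume worth counting

* target, in percent of the substrate first charged, at 2.0 h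
* the option that brings most further target ("none" if no option brings more than 2 percentage points) (Saturday's / Friday's / Sunday's / Monday's / none)
* target present, with what was taken out counted in, in percent of the substrate first charged, after Friday's
* target present, with what was taken out counted in, in percent of the substrate first charged, after Sunday's

Two chemists read the beta run alike: substrate is down to 0.2% at 30.0 min, while target creeps to 21.7% at 80.0 min. They dispute what holds target there.

The second chemist suspects the partner of being the limiting reagent, the charge that runs out first and caps the product. Her quantity is the partner use, moles of target standing per mole of partner charged, which leaves time out once target has levelled: 0.167 from the last beta reading. The delta run, still rising at its last reading, gives 0.157, so she treats the use as a property of the partner. Saturday's addition should then bring 11 percentage points, and she names Saturday's as best.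

The first chemist made the forecast: target 22% at 2.0 h, best none, 22% after Friday's and 22% after Sunday's. Her ground against the addition: “Partner is in excess and substrate is exhausted, so more partner shouldn't help.”

The simulated beta flask gives 22.8% at 2.0 h, and the best option is none. Saturday's brings 1.5 points, under the margin of 2 points. Friday's brings 0.35 points, Sunday's 0.45 points and Monday's 0.45 points, so target, with what was taken out counted in, stands at 23.2% after Friday's and 23.3% after Sunday's.

    open intermediate → decomposed reagent (k = 0.00820 min⁻¹, Ea = 104 kJ mol⁻¹)
    substrate → open intermediate (k = 0.220 min⁻¹, Ea = 83.0 kJ mol⁻¹)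
    2 second intermediate → homo product (k = 0.260 M⁻¹ min⁻¹, Ea = 62.0 kJ mol⁻¹)
    open intermediate + capture agent → trapped intermediate (k = 0.160 M⁻¹ min⁻¹, Ea = 49.0 kJ mol⁻¹)
    partner → second intermediate (k = 1.10 min⁻¹, Ea = 84.0 kJ mol⁻¹)
    open intermediate + second intermediate → target (k = 0.150 M⁻¹ min⁻¹, Ea = 60.0 kJ mol⁻¹)
    (constants at 35 °C)

In the beta flask the partner use at 2.0 h is 0.176, yet the added partner brought 1.5 points, not 11 points. The second chemist's view has its region in the starting charge: at 0.0781 M of partner the answer has moved by 5 points. A neighbouring flask, the beta recipe with 0.052 M of partner, has target predicted by her use at 8.68%. It gives 14.2%, a partner use of 0.272. At 120 min that neighbour flask has 0% of its partner left and holds 8.39% of open intermediate.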